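## Retrosynthetic overview

1. Germacranolide numbering is used: ring C1–C10, lactone C6–O–C12(=O)–C11=C7, C13 = CH2OAc, C14 = CH2OH, C15 = CH3. Enabling feature: C2=C3 is the only C=C inside the ten-membered ring. It is cis, and both its allylic carbons are oxirane carbons (C1 of oxirane C1–C10, C4 of oxirane C4–C5). With C6–C7 locked in the butenolide, six of the other eight ring atoms sit in small rings that bend the chain.
2. Last disconnection: C2=C3, by ring-closing metathesis of a bis(vinyloxirane) butenolide. Before it: C6–C7 and O6–C12, by Cr/Ni alkenylation–lactonisation of a cis-epoxy aldehyde with a (Z)-β-iodoenoate, where Felkin–Anh control sets C6.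
3. Epoxy aldehyde: commercial Z-enynol, semihydrogenation, Sharpless epoxidation (C4, C5), oxidation. Iodoenoate: allylmagnesiation/iodination of propargyl alcohol (C1=C10 geometry), catalytic asymmetric propiolate addition (C8), iodo-aldol (tetrasubstituted C7=C11 plus C13), Sharpless epoxidation (C1, C10).
4. Order of ring formation: oxirane C4–C5 (step 2), oxirane C1–C10 (step 13), butenolide (step 14), ten-membered carbocycle (step 15).

Key step: step 15

Remark (assumption): the (R,R)-ProPhenol/Me2Zn catalyst is taken to give the (S)-carbinol at C8. If the sense of induction is the opposite, the equally available (S,S)-ligand is used.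

## Route

Step 1
Reactants: 1 (2Z)-3-methylpent-2-en-4-yn-1-ol
Product: 2 (2Z)-3-methylpenta-2,4-dien-1-ol
Conditions: H2 (1 atm), Lindlar catalyst, quinoline, Et2O/pentane, 0 °C, stopped after one equivalent of H2
Reagents that add atoms: none
Why: Lindlar semihydrogenation reduces the terminal alkyne of the enyne to the vinyl group on the poisoned Pd surface and leaves the trisubstituted Z-olefin alone, so the C3/C6-cis relation of the later oxirane comes directly from the commercial alcohol.

Step 2
Reactants: 2 (2Z)-3-methylpenta-2,4-dien-1-ol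
Product: 3 [(2S,3R)-3-ethenyl-3-methyloxiran-2-yl]methanol
Conditions: Ti(OiPr)4 (cat.), L-(+)-diethyl tartrate (cat.), t-BuOOH, 4 Å MS, CH2Cl2, −25 °C
Reagents that add atoms: tert-butyl hydroperoxide, CC(C)(C)OO
Why: In the Katsuki–Sharpless asymmetric epoxidation only the olefin of the Ti-bound allylic alcohol is oxidised (the vinyl group is not), L-(+)-tartrate directs oxygen to the face that gives C5 (S) and C4 (R) as for nerol-type Z-allylic alcohols, and the Z-geometry makes the oxirane cis (C3 and C6 on the same side).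

Step 3
Reactants: 3 [(2S,3R)-3-ethenyl-3-methyloxiran-2-yl]methanol
Product: 4 (2R,3R)-3-ethenyl-3-methyloxirane-2-carbaldehyde
Conditions: TEMPO (cat.), PhI(OAc)2, CH2Cl2, 0 °C to rt, used as a solution
Reagents that add atoms: none
Why: The TEMPO/PhI(OAc)2 (oxoammonium) oxidation stops at the aldehyde, is routine for 2,3-epoxy alcohols, and does not epimerise C5 because the oxirane C–H is not enolised under these near-neutral conditions (the descriptor changes only through CIP priorities).

Step 4
Reactants: 5 prop-2-yn-1-ol; 6 allylmagnesium bromide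
Product: 8 (2Z)-2-(iodomethylidene)pent-4-en-1-ol, via vinylmagnesium alkoxide 7 (not isolated)
Conditions: 6 (2.5 equiv), CuI (cat.), Et2O/THF, 0 °C to rt; then I2, THF, −40 to 0 °C
Reagents that add atoms: iodine, II
Why: In the alkoxide-directed anti-carbomagnesiation of a propargylic alcohol the allyl group goes to the inner alkyne carbon (C10) and Mg to the terminal carbon (C1) cis to CH2O– in a five-membered chelate, and iodinolysis with retention gives the Z-iodide that fixes the later C2-cis-to-C14 (C2-trans-to-C9) geometry.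

Step 5
Reactants: 8 (2Z)-2-(iodomethylidene)pent-4-en-1-ol
Product: 9 tert-butyl{[(2Z)-2-(iodomethylidene)pent-4-en-1-yl]oxy}dimethylsilane
Conditions: TBSCl, imidazole, CH2Cl2, 0 °C to rt
Reagents that add atoms: tert-butyldimethylsilyl chloride, CC(C)(C)[Si](C)(C)Cl
Why: Standard imidazole-promoted silylation masks the C14 hydroxyl, which would otherwise form a lactol with the aldehyde made in the next step.

Step 6
Reactants: 9 tert-butyl{[(2Z)-2-(iodomethylidene)pent-4-en-1-yl]oxy}dimethylsilane
Product: 11 (3Z)-3-{[(tert-butyldimethylsilyl)oxy]methyl}-4-iodobut-3-enal, via vicinal diol 10 (not isolated)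
Conditions: OsO4 (cat.), NaIO4, 2,6-lutidine, dioxane/H2O, rt
Reagents that add atoms: osmium tetroxide, O=[Os](=O)(=O)=O; sodium periodate, [Na+].[O-]I(=O)(=O)=O
Why: In the Lemieux–Johnson cleavage the electron-rich monosubstituted olefin is dihydroxylated far faster than the iodine-bearing trisubstituted one, and the lutidine buffer keeps the β,γ-unsaturated aldehyde (C8) out of conjugation.

Step 7
Reactants: 11 (3Z)-3-{[(tert-butyldimethylsilyl)oxy]methyl}-4-iodobut-3-enal; 12 methyl propiolate
Product: 13 methyl (4S,6Z)-6-{[(tert-butyldimethylsilyl)oxy]methyl}-4-hydroxy-7-iodohept-6-en-2-ynoate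
Conditions: Me2Zn, (R,R)-ProPhenol (cat.), Ph3P=O (cat.), toluene, 4 °C
Reagents that add atoms: none
Why: In the dinuclear-zinc (ProPhenol) catalysed asymmetric alkynylation of an aldehyde with methyl propiolate the chiral Zn2 pocket binds aldehyde and zinc acetylide together and sets the new stereocentre C8 (S) under catalyst control.

Step 8
Reactants: 13 methyl (4S,6Z)-6-{[(tert-butyldimethylsilyl)oxy]methyl}-4-hydroxy-7-iodohept-6-en-2-ynoate
Product: 14 methyl (4S,6Z)-6-{[(tert-butyldimethylsilyl)oxy]methyl}-4-hydroxynona-6,8-dien-2-ynoate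
Conditions: tributyl(vinyl)stannane, Pd2(dba)3 (cat.), AsPh3 (cat.), NMP, rt
Reagents that add atoms: tributyl(vinyl)stannane, C=C[Sn](CCCC)(CCCC)CCCC
Why: The Stille coupling of the alkenyl iodide proceeds with retention of geometry under neutral conditions that spare the base-sensitive γ-hydroxy ynoate, and it is placed here so that only one C–I bond is present.

Step 9
Reactants: 14 methyl (4S,6Z)-6-{[(tert-butyldimethylsilyl)oxy]methyl}-4-hydroxynona-6,8-dien-2-ynoate
Product: 15 methyl (2Z,4S,6Z)-6-{[(tert-butyldimethylsilyl)oxy]methyl}-4-hydroxy-2-(hydroxymethyl)-3-iodonona-2,6,8-trienoate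
Conditions: MgI2, monomeric CH2O (solution), CH2Cl2, −20 to 0 °C; aq. NH4Cl/Na2S2O3
Reagents that add atoms: magnesium iodide, [Mg+2].[I-].[I-]; formaldehyde, C=O
Why: In this β-iodo Morita–Baylis–Hillman (halo-aldol) three-component coupling iodide adds to C7 of the Mg-activated ynoate and the magnesium allenolate is hydroxymethylated at C11 on the side away from iodine (net anti addition, as in the hydroiodination of 2-ynoates), which places I cis to CO2Me and C8 cis to C13, the geometry the butenolide needs.

Step 10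
Reactants: 15 methyl (2Z,4S,6Z)-6-{[(tert-butyldimethylsilyl)oxy]methyl}-4-hydroxy-2-(hydroxymethyl)-3-iodonona-2,6,8-trienoate
Product: 16 methyl (2Z,4S,6Z)-2-(acetoxymethyl)-6-{[(tert-butyldimethylsilyl)oxy]methyl}-4-hydroxy-3-iodonona-2,6,8-trienoate
Conditions: Ac2O (1 equiv), 2,4,6-collidine, CH2Cl2, −20 to 0 °C
Reagents that add atoms: acetic anhydride, CC(=O)OC(C)=O
Why: Chemoselective acetylation should succeed because the primary allylic C13 carbinol is acylated faster than the secondary C8 carbinol, which is crowded by the iodoalkene.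

Step 11
Reactants: 16 methyl (2Z,4S,6Z)-2-(acetoxymethyl)-6-{[(tert-butyldimethylsilyl)oxy]methyl}-4-hydroxy-3-iodonona-2,6,8-trienoate
Product: 17 methyl (2Z,4S,6Z)-2-(acetoxymethyl)-6-{[(tert-butyldimethylsilyl)oxy]methyl}-3-iodo-4-(methacryloyloxy)nona-2,6,8-trienoate
Conditions: methacrylic anhydride, DMAP (cat.), Et3N, BHT (trace), CH2Cl2, 0 °C
Reagents that add atoms: methacrylic anhydride, C=C(C)C(=O)OC(=O)C(C)=C
Why: DMAP-catalysed acyl transfer esterifies the only free hydroxyl (C8–OH) without breaking a bond to C8, so the configuration is kept.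

Step 12
Reactants: 17 methyl (2Z,4S,6Z)-2-(acetoxymethyl)-6-{[(tert-butyldimethylsilyl)oxy]methyl}-3-iodo-4-(methacryloyloxy)nona-2,6,8-trienoate
Product: 18 methyl (2Z,4S,6Z)-2-(acetoxymethyl)-6-(hydroxymethyl)-3-iodo-4-(methacryloyloxy)nona-2,6,8-trienoate
Conditions: HF·pyridine, pyridine, THF, 0 °C
Reagents that add atoms: none
Why: Fluoride-driven desilylation (Si–F bond strength) under buffered conditions leaves the three esters, the alkenyl iodide and the diene untouched and frees the C14 hydroxyl that must direct the next step.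

Step 13
Reactants: 18 methyl (2Z,4S,6Z)-2-(acetoxymethyl)-6-(hydroxymethyl)-3-iodo-4-(methacryloyloxy)nona-2,6,8-trienoate
Product: 19 methyl (2Z,4S)-2-(acetoxymethyl)-5-[(2S,3R)-3-ethenyl-2-(hydroxymethyl)oxiran-2-yl]-3-iodo-4-(methacryloyloxy)pent-2-enoate
Conditions: Ti(OiPr)4 (cat.), L-(+)-diethyl tartrate (cat.), t-BuOOH, 4 Å MS, CH2Cl2, −20 °C
Reagents that add atoms: tert-butyl hydroperoxide, CC(C)(C)OO
Why: In the Katsuki–Sharpless epoxidation of a 2,4-dienol only the C10=C1 bond next to the Ti-bound C14–OH reacts, L-(+)-tartrate sets C10 (S) and C1 (R) under reagent control, and the olefin geometry from step 4 makes C2 and C9 trans on the oxirane.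

Step 14
Reactants: 19 methyl (2Z,4S)-2-(acetoxymethyl)-5-[(2S,3R)-3-ethenyl-2-(hydroxymethyl)oxiran-2-yl]-3-iodo-4-(methacryloyloxy)pent-2-enoate; 4 (2R,3R)-3-ethenyl-3-methyloxirane-2-carbaldehyde
Product: 21 (1S)-1-{(2S)-4-(acetoxymethyl)-2-[(2S,3R)-3-ethenyl-3-methyloxiran-2-yl]-5-oxo-2,5-dihydrofuran-3-yl}-2-[(2S,3R)-3-ethenyl-2-(hydroxymethyl)oxiran-2-yl]ethyl 2-methylprop-2-enoate, via open-chain hydroxy ester 20 (not isolated)
Conditions: CrCl2 (excess), NiCl2 (1 mol %), degassed DMSO, rt; aqueous potassium serinate work-up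
Reagents that add atoms: none
Why: In the Nozaki–Hiyama–Kishi alkenylation with spontaneous lactonisation Ni(0) inserts into C7–I, transmetallation gives a configurationally stable alkenylchromium(III) that adds only to the aldehyde, anti to the C5–O bond (Felkin–Anh, the cis C4 substituent blocking the other trajectory) to set C6 (S), and the chromium alkoxide held cis to CO2Me closes the butenolide with loss of methoxide.

Step 15
Reactants: 21 (1S)-1-{(2S)-4-(acetoxymethyl)-2-[(2S,3R)-3-ethenyl-3-methyloxiran-2-yl]-5-oxo-2,5-dihydrofuran-3-yl}-2-[(2S,3R)-3-ethenyl-2-(hydroxymethyl)oxiran-2-yl]ethyl 2-methylprop-2-enoate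
Product: 22 target, (1R,4R,5S,6S,8S,10S)-13-acetoxy-1,10:4,5-diepoxy-14-hydroxy-8-(methacryloyloxy)germacra-2Z,7(11)-dien-12,6-olide
Conditions: Hoveyda–Grubbs II catalyst (10 mol %, in portions), 1,4-benzoquinone (cat.), toluene, 1 mM, 40–60 °C, argon sparge
Reagents that add atoms: none
Why: Ring-closing olefin metathesis (Chauvin mechanism): the Ru alkylidene loads on the less hindered C1-vinyl group (C2=CH2), the resulting C2 alkylidene engages the neopentylic C4-vinyl group (C3=CH2) through a metallacyclobutane, and ethene leaves irreversibly under sparging. The closest known chemistry is the RCM closure of ten-membered carbocycles in densely oxygenated terpenoid precursors, which delivers Z-olefins, together with RCM and cross-metathesis of vinyl oxiranes, which tolerate Ru carbenes. The only ring closed is the ten-membered carbocycle, by head-to-head union of C2 and C3 to an endocyclic olefin, while both oxiranes and the butenolide are spectators. No stereocentre is formed; the element set is the C2=C3 geometry, and Z is expected because an E-olefin between the trans-oxirane C1–C10, the cis-oxirane C4–C5 and the planar C6–C7 edge would be a far more strained cyclodecene, so reversible metathesis should return E-product and oligomers to the Z-monomer. The step needs chemoselectivity among five C=C bonds and monomer-over-oligomer selectivity: the 1,1-disubstituted electron-poor methacrylate and the tetrasubstituted butenolide olefin are inert to the catalyst, and the cis-oxirane plus the cisoid butenolide edge fold the chain so that C2 and C3 meet at high dilution. In one operation the last C–C bond, the carbocycle and the last stereo-element are made on the unprotected substrate, and the product is the target itself.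

## Compound list

1 | (2Z)-3-methylpent-2-en-4-yn-1-ol | OC/C=C(C)\C#C | starting material
2 | (2Z)-3-methylpenta-2,4-dien-1-ol | OC/C=C(C)\C=C | intermediate
3 | [(2S,3R)-3-ethenyl-3-methyloxiran-2-yl]methanol | OC[C@@H]1O[C@]1(C)C=C | intermediate
4 | (2R,3R)-3-ethenyl-3-methyloxirane-2-carbaldehyde | O=C[C@@H]1O[C@]1(C)C=C | intermediate
5 | prop-2-yn-1-ol | C#CCO | starting material
6 | allylmagnesium bromide | C=CC[Mg]Br | starting material
7 | bromomagnesium (2Z)-2-[(bromomagnesio)methylidene]pent-4-en-1-olate (Mg cis to CH2O) | Br[Mg]OC/C(CC=C)=C\[Mg]Br | intermediate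
8 | (2Z)-2-(iodomethylidene)pent-4-en-1-ol | OC/C(CC=C)=C\I | intermediate
9 | tert-butyl{[(2Z)-2-(iodomethylidene)pent-4-en-1-yl]oxy}dimethylsilane | CC(C)(C)[Si](C)(C)OC/C(CC=C)=C\I | intermediate
10 | (4Z)-4-{[(tert-butyldimethylsilyl)oxy]methyl}-5-iodopent-4-ene-1,2-diol (both C2 epimers) | CC(C)(C)[Si](C)(C)OC/C(CC(O)CO)=C\I | intermediate
11 | (3Z)-3-{[(tert-butyldimethylsilyl)oxy]methyl}-4-iodobut-3-enal | CC(C)(C)[Si](C)(C)OC/C(CC=O)=C\I | intermediate
12 | methyl propiolate | C#CC(=O)OC | starting material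
13 | methyl (4S,6Z)-6-{[(tert-butyldimethylsilyl)oxy]methyl}-4-hydroxy-7-iodohept-6-en-2-ynoate | CC(C)(C)[Si](C)(C)OC/C(C[C@H](O)C#CC(=O)OC)=C\I | intermediate
14 | methyl (4S,6Z)-6-{[(tert-butyldimethylsilyl)oxy]methyl}-4-hydroxynona-6,8-dien-2-ynoate | CC(C)(C)[Si](C)(C)OC/C(C[C@H](O)C#CC(=O)OC)=C\C=C | intermediate
15 | methyl (2Z,4S,6Z)-6-{[(tert-butyldimethylsilyl)oxy]methyl}-4-hydroxy-2-(hydroxymethyl)-3-iodonona-2,6,8-trienoate | CC(C)(C)[Si](C)(C)OC/C(C[C@H](O)/C(I)=C(\CO)C(=O)OC)=C\C=C | intermediate
16 | methyl (2Z,4S,6Z)-2-(acetoxymethyl)-6-{[(tert-butyldimethylsilyl)oxy]methyl}-4-hydroxy-3-iodonona-2,6,8-trienoate | CC(C)(C)[Si](C)(C)OC/C(C[C@H](O)/C(I)=C(\COC(C)=O)C(=O)OC)=C\C=C | intermediate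
17 | methyl (2Z,4S,6Z)-2-(acetoxymethyl)-6-{[(tert-butyldimethylsilyl)oxy]methyl}-3-iodo-4-(methacryloyloxy)nona-2,6,8-trienoate | CC(C)(C)[Si](C)(C)OC/C(C[C@H](OC(=O)C(C)=C)/C(I)=C(\COC(C)=O)C(=O)OC)=C\C=C | intermediate
18 | methyl (2Z,4S,6Z)-2-(acetoxymethyl)-6-(hydroxymethyl)-3-iodo-4-(methacryloyloxy)nona-2,6,8-trienoate | OC/C(C[C@H](OC(=O)C(C)=C)/C(I)=C(\COC(C)=O)C(=O)OC)=C\C=C | intermediate
19 | methyl (2Z,4S)-2-(acetoxymethyl)-5-[(2S,3R)-3-ethenyl-2-(hydroxymethyl)oxiran-2-yl]-3-iodo-4-(methacryloyloxy)pent-2-enoate | C=C(C)C(=O)O[C@@H](C[C@@]1(CO)O[C@@H]1C=C)/C(I)=C(\COC(C)=O)C(=O)OC | intermediate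
20 | open-chain γ-hydroxy ester (formed as its Cr(III) alkoxide): 19 with I replaced by the (S)-CH(OH) carbon C6 that carries the (2S,3R)-3-ethenyl-3-methyloxiran-2-yl group, C6 cis to CO2Me | C=C(C)C(=O)O[C@@H](C[C@@]1(CO)O[C@@H]1C=C)/C([C@H](O)[C@@H]1O[C@]1(C)C=C)=C(\COC(C)=O)C(=O)OC | intermediate
21 | (1S)-1-{(2S)-4-(acetoxymethyl)-2-[(2S,3R)-3-ethenyl-3-methyloxiran-2-yl]-5-oxo-2,5-dihydrofuran-3-yl}-2-[(2S,3R)-3-ethenyl-2-(hydroxymethyl)oxiran-2-yl]ethyl 2-methylprop-2-enoate | C=C(C)C(=O)O[C@@H](C[C@@]1(CO)O[C@@H]1C=C)C1=C(COC(C)=O)C(=O)O[C@@H]1[C@@H]1O[C@]1(C)C=C | intermediate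
22 | (1R,4R,5S,6S,8S,10S)-13-acetoxy-1,10:4,5-diepoxy-14-hydroxy-8-(methacryloyloxy)germacra-2Z,7(11)-dien-12,6-olide (CNP0207684.1) | C=C(C)C(=O)O[C@H]1C[C@@]2(CO)O[C@@H]2/C=C\[C@@]2(C)O[C@H]2[C@H]2OC(=O)C(COC(C)=O)=C12 | target

## Step count and risks

Total step count: 15. Longest linear sequence: 12 steps (steps 4–15, from propargyl alcohol).

**Risk 1, step 15.** Intermolecular metathesis may outrun closure of the strained ring. The neopentylic C4-vinyl group may engage slowly. The catalyst may be lost through opening of a vinyl oxirane.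

The fallback changes the bond that closes the carbocycle. It sets out from 19 and 3 and comes back at 22.
- The two alcohols are joined with iPr2SiCl2/imidazole (sequential addition) to the mixed diisopropylsilyl bis-ether F1.
- Silicon-tethered RCM closes the more flexible eleven-membered (Z)-siladioxacycle F2.
- HF·pyridine removes the tether and gives the open-chain bis-epoxy diol F3.
- TEMPO/PhI(OAc)2 oxidises the less hindered C6 carbinol (the C14 carbinol is neopentylic) to the epoxy aldehyde F4.
- An intramolecular Nozaki–Hiyama–Kishi reaction with lactonisation forms C6–C7 and gives 22.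

**Risk 2, step 14.** Cr(II)/iodide may open the vinyl oxiranes reductively to allylchromium species. Metal insertion at the tetrasubstituted iodide may be sluggish. Facial selectivity at C6 may be poor.

The fallback moves the coupling ahead of the second epoxidation. It sets out from 17 and 4 and comes back at 21.
- The silyl-protected dienyl iodide 17 carries neither an oxirane nor a free hydroxyl. It is coupled with 4 under Cr/Ni conditions to the silyl-protected dienyl butenolide F5.
- Buffered HF·pyridine gives the dienol butenolide F6.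
- Sharpless epoxidation with L-(+)-diethyl tartrate, directed by C14–OH, gives 21.

**Risk 3, step 9.** The Lewis-acidic iodide source may attack the diene or the allylic silyl ether. Conjugate addition to the internal ynoate may be slow. The olefin geometry may erode through allenolate equilibration.

The fallback runs the halo-aldol before the diene exists and relies on I-over-Br selectivity. It sets out from 13 and comes back at 21.
- Bromo-aldol of 13 (MgBr2·OEt2 or TMSBr, CH2O) gives the β-bromo diol F7.
- Selective acetylation gives the acetate F8, and methacrylation gives the bromo iodide F9.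
- Stille vinylation at rt takes place only at the C1–I bond and gives the bromo diene F10.
- HF·pyridine gives the bromo dienol F11, and Sharpless epoxidation gives the bromo epoxy alcohol F12.
- Cr/Ni coupling of the activated alkenyl bromide with 4, followed by lactonisation, gives 21.

## Further compounds

F1 | step 15 | mixed diisopropylsilyl bis-ether of 19 (through O14) and 3 (through O6) | C=C(C)C(=O)O[C@@H](C[C@@]1(CO[Si](C(C)C)(C(C)C)OC[C@@H]2O[C@]2(C)C=C)O[C@@H]1C=C)/C(I)=C(\COC(C)=O)C(=O)OC
F2 | step 15 | eleven-membered (Z)-siladioxacycle from RCM of F1 (C2=C3 formed, both oxiranes fused to the ring) | C=C(C)C(=O)O[C@@H](C[C@]12CO[Si](C(C)C)(C(C)C)OC[C@@H]3O[C@]3(C)/C=C\[C@H]1O2)/C(I)=C(\COC(C)=O)C(=O)OC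
F3 | step 15 | open-chain (2Z)-bis-epoxy diol iodoenoate (free C6–OH and C14–OH) | C=C(C)C(=O)O[C@@H](C[C@@]1(CO)O[C@@H]1/C=C\[C@@]1(C)O[C@H]1CO)/C(I)=C(\COC(C)=O)C(=O)OC
F4 | step 15 | open-chain epoxy aldehyde iodoenoate (C6 = CHO) | C=C(C)C(=O)O[C@@H](C[C@@]1(CO)O[C@@H]1/C=C\[C@@]1(C)O[C@H]1C=O)/C(I)=C(\COC(C)=O)C(=O)OC
F5 | step 14 | silyl-protected dienyl butenolide (21 with C10=C1 still an olefin and C14–OTBS) | CC(C)(C)[Si](C)(C)OC/C(C[C@H](OC(=O)C(C)=C)C1=C(COC(C)=O)C(=O)O[C@@H]1[C@@H]1O[C@]1(C)C=C)=C\C=C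
F6 | step 14 | dienol butenolide (F5 without the silyl group) | OC/C(C[C@H](OC(=O)C(C)=C)C1=C(COC(C)=O)C(=O)O[C@@H]1[C@@H]1O[C@]1(C)C=C)=C\C=C
F7 | step 9 | methyl (2Z,4S,6Z)-3-bromo-6-{[(tert-butyldimethylsilyl)oxy]methyl}-4-hydroxy-2-(hydroxymethyl)-7-iodohepta-2,6-dienoate | CC(C)(C)[Si](C)(C)OC/C(C[C@H](O)/C(Br)=C(\CO)C(=O)OC)=C\I
F8 | step 9 | C13 acetate of F7 | CC(C)(C)[Si](C)(C)OC/C(C[C@H](O)/C(Br)=C(\COC(C)=O)C(=O)OC)=C\I
F9 | step 9 | C8 methacrylate of F8 | CC(C)(C)[Si](C)(C)OC/C(C[C@H](OC(=O)C(C)=C)/C(Br)=C(\COC(C)=O)C(=O)OC)=C\I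
F10 | step 9 | bromo analogue of 17 | CC(C)(C)[Si](C)(C)OC/C(C[C@H](OC(=O)C(C)=C)/C(Br)=C(\COC(C)=O)C(=O)OC)=C\C=C
F11 | step 9 | bromo analogue of 18 | OC/C(C[C@H](OC(=O)C(C)=C)/C(Br)=C(\COC(C)=O)C(=O)OC)=C\C=C
F12 | step 9 | bromo analogue of 19 | C=C(C)C(=O)O[C@@H](C[C@@]1(CO)O[C@@H]1C=C)/C(Br)=C(\COC(C)=O)C(=O)OC
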